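**Plan**

- With isochromene locants (ring A: C1, O2, C3, C4, C4a, C8a; ring B: C4a, C5, C6, C7, C8, C8a; side chain C1′–C7′), the C6 ketone beside the tertiary carbinol C7 in ring B is an α-ketol. Ring B is therefore cut at C7–C8 and contracted to a cyclopenta[c]pyran whose C6 carries a hydroxyl and an acetyl group (the acetyl carbon is the later C7).
- Further cuts: O2–C3 (alkynol hydroalkoxylation), C6–acetyl (1-ethoxyvinyllithium), C4–C4a (acetylide addition, then oxidative 1,3-transposition), C8a–C1 (formaldehyde aldol), C2′–C3′ (Suzuki–Miyaura coupling), and the C3≡C4 alkyne from a dienal.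
- Forward order: the side chain is built as a dienyne and joined to a cyclopentenone, which is the later five-membered carbocycle. Ring A is then closed by 6-endo hydroalkoxylation. Ring B arises last, by one-carbon enlargement of the carbocycle.
- Stereochemistry: C5′ from (S)-2-methylbutan-1-ol; C8 from (R)-4-silyloxycyclopentenone; C8a by an aldol trans to C8; the C6 carbinol by addition anti to the C8 silyloxy group; C7 by the chelated 1,2-shift; 3′Z from a Stork–Zhao olefination and 1′E from an (E)-alkenylboronate.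

Key step: step 12

Remark: the side-chain geometry is taken as written in the SMILES (1′E,3′Z). Target locants are used for the matching atoms of all intermediates. TBS = tert-butyldimethylsilyl, TES = triethylsilyl.

**Step 1**
Reactants: 1 (S)-2-methylbutan-1-ol
Product: 2 (S)-2-methylbutanal
Conditions: TEMPO (cat.), KBr (cat.), NaOCl, NaHCO3, CH2Cl2/H2O, 0 °C; distillation
Reagents that add atoms: none
Why: Anelli oxidation (oxoammonium-mediated) stops at the aldehyde and, run cold near pH 9 with short contact, should leave the α-stereocentre (later C5′) intact.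

**Step 2**
Reactants: 2 (S)-2-methylbutanal
Product: 3 (2Z,4S)-2-iodo-4-methylhex-2-ene
Conditions: EtPPh3I, n-BuLi, THF, 23 °C; I2, −78 °C; NaN(SiMe3)2, −20 °C; then 2, −78 → 23 °C
Reagents that add atoms: ethyltriphenylphosphonium iodide, CC[P+](c1ccccc1)(c1ccccc1)c1ccccc1.[I-]; iodine, II
Why: Stork–Zhao olefination with the α-iodo ylide should give the (Z)-2-iodoalk-2-ene (iodine cis to the sec-butyl group), which fixes the 3′Z geometry.

**Step 3**
Reactants: 3 (2Z,4S)-2-iodo-4-methylhex-2-ene; 4 (E)-2-(3,3-diethoxyprop-1-en-1-yl)-4,4,5,5-tetramethyl-1,3,2-dioxaborolane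
Product: 6 (2E,4Z,6S)-4,6-dimethylocta-2,4-dienal, via dienal diethyl acetal 5 (not isolated)
Conditions: Pd(PPh3)4 (5 mol %), aq. NaOH, THF, 50 °C; then aq. HCl to pH 2–3, 0 °C, 15 min
Reagents that add atoms: water, O
Why: Suzuki–Miyaura coupling with zerovalent palladium proceeds with retention at both alkenyl carbons (3′Z from 3, 1′E from 4), and the allylic acetal should hydrolyse in the cold before the 4Z bond can isomerise.

**Step 4**
Reactants: 6 (2E,4Z,6S)-4,6-dimethylocta-2,4-dienal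
Product: 7 (3E,5Z,7S)-5,7-dimethylnona-3,5-dien-1-yne
Conditions: Me3SiCHN2, n-BuLi, THF, −78 °C; then 6, −78 → 0 °C; H2O
Reagents that add atoms: (trimethylsilyl)diazomethane, C[Si](C)(C)C=[N+]=[N-]
Why: Colvin homologation (Peterson elimination to a diazoalkene, then 1,2-hydride shift of the alkylidene carbene) turns the aldehyde into the terminal alkyne without a protic nucleophile that could add to the dienal.

**Step 5**
Reactants: 8 (R)-4-(tert-butyldimethylsilyloxy)cyclopent-2-en-1-one
Product: 10 (4S,5R)-4-(tert-butyldimethylsilyloxy)-5-(hydroxymethyl)cyclopent-2-en-1-one, via lithium enolate 9 (not isolated)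
Conditions: LiN(iPr)2, THF, −78 °C; CH2O (monomeric, in THF), −78 °C; AcOH, −78 °C
Reagents that add atoms: formaldehyde, C=O
Why: Kinetic aldol hydroxymethylation of the α′ lithium enolate; formaldehyde adds trans to the neighbouring silyloxy group, which sets C8a, and loss of silyloxide from the enolate should be slow at −78 °C because it would generate a cyclopentadienone.

**Step 6**
Reactants: 10 (4S,5R)-4-(tert-butyldimethylsilyloxy)-5-(hydroxymethyl)cyclopent-2-en-1-one
Product: 11 (4S,5R)-4-(tert-butyldimethylsilyloxy)-5-[(triethylsilyloxy)methyl]cyclopent-2-en-1-one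
Conditions: Et3SiCl, imidazole, CH2Cl2, 0 °C
Reagents that add atoms: chlorotriethylsilane, CC[Si](Cl)(CC)CC
Why: Imidazole-promoted silylation of the only hydroxyl; the primary TES ether is chosen because mild acid removes it later beside the secondary TBS ether.

**Step 7**
Reactants: 11 (4S,5R)-4-(tert-butyldimethylsilyloxy)-5-[(triethylsilyloxy)methyl]cyclopent-2-en-1-one; 7 (3E,5Z,7S)-5,7-dimethylnona-3,5-dien-1-yne
Product: 13 (1RS,4S,5R)-4-(tert-butyldimethylsilyloxy)-1-[(3E,5Z,7S)-5,7-dimethylnona-3,5-dien-1-yn-1-yl]-5-[(triethylsilyloxy)methyl]cyclopent-2-en-1-ol, via lithium acetylide 12 (not isolated)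
Conditions: 7, n-BuLi, THF, −78 °C; then 11, −78 °C; H2O
Reagents that add atoms: none
Why: 1,2-Addition of a lithium acetylide to the enone carbonyl forms C4–C4a; the carbinol configuration need not be controlled because this carbon becomes sp2 in step 8.

**Step 8**
Reactants: 13 (1RS,4S,5R)-4-(tert-butyldimethylsilyloxy)-1-[(3E,5Z,7S)-5,7-dimethylnona-3,5-dien-1-yn-1-yl]-5-[(triethylsilyloxy)methyl]cyclopent-2-en-1-ol
Product: 14 (4R,5R)-5-(tert-butyldimethylsilyloxy)-3-[(3E,5Z,7S)-5,7-dimethylnona-3,5-dien-1-yn-1-yl]-4-[(triethylsilyloxy)methyl]cyclopent-2-en-1-one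
Conditions: [C5H5NH][CrO3Cl] (pyridinium chlorochromate), NaOAc, 4 Å molecular sieves, CH2Cl2, 23 °C
Reagents that add atoms: pyridinium chlorochromate, [O-][Cr](=O)(=O)Cl.c1cc[nH+]cc1
Why: Babler–Dauben oxidative transposition: the tertiary allylic chromate ester undergoes a [3,3]-shift to C6 and is oxidised there, so both carbinol epimers converge on the β-alkynyl enone with its ketone next to C8.

**Step 9**
Reactants: 14 (4R,5R)-5-(tert-butyldimethylsilyloxy)-3-[(3E,5Z,7S)-5,7-dimethylnona-3,5-dien-1-yn-1-yl]-4-[(triethylsilyloxy)methyl]cyclopent-2-en-1-one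
Product: 15 (1S,4R,5R)-5-(tert-butyldimethylsilyloxy)-3-[(3E,5Z,7S)-5,7-dimethylnona-3,5-dien-1-yn-1-yl]-1-(1-ethoxyvinyl)-4-[(triethylsilyloxy)methyl]cyclopent-2-en-1-ol
Conditions: ethyl vinyl ether, t-BuLi, THF, −78 → 0 °C; then 14, −78 °C; H2O
Reagents that add atoms: ethyl vinyl ether, C=COCC
Why: 1,2-Addition of the acyl-anion equivalent 1-ethoxyvinyllithium; attack anti to the adjacent, non-chelating C8 silyloxy group (Felkin–Anh) should put the masked acetyl on the face of the C1 substituent and the C6 hydroxyl cis to O8.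

**Step 10**
Reactants: 15 (1S,4R,5R)-5-(tert-butyldimethylsilyloxy)-3-[(3E,5Z,7S)-5,7-dimethylnona-3,5-dien-1-yn-1-yl]-1-(1-ethoxyvinyl)-4-[(triethylsilyloxy)methyl]cyclopent-2-en-1-ol
Product: 17 1-[(1S,4R,5R)-5-(tert-butyldimethylsilyloxy)-3-[(3E,5Z,7S)-5,7-dimethylnona-3,5-dien-1-yn-1-yl]-1-hydroxy-4-(hydroxymethyl)cyclopent-2-en-1-yl]ethan-1-one, via triethylsilyl-protected acetyl carbinol 16 (not isolated)
Conditions: AcOH/THF/H2O 3:1:1, 0 → 23 °C
Reagents that add atoms: water, O
Why: Enol ether hydrolysis (rate-limiting C-protonation of the electron-rich 1-alkoxyvinyl group, general-acid catalysed) should unmask the acetyl group before the allylic carbinol can ionise, and the same medium then cleaves the primary TES ether while the hindered secondary TBS ether stays.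

**Step 11**
Reactants: 17 1-[(1S,4R,5R)-5-(tert-butyldimethylsilyloxy)-3-[(3E,5Z,7S)-5,7-dimethylnona-3,5-dien-1-yn-1-yl]-1-hydroxy-4-(hydroxymethyl)cyclopent-2-en-1-yl]ethan-1-one
Product: 18 1-[(6S,7R,7aR)-7-(tert-butyldimethylsilyloxy)-3-[(1E,3Z,5S)-3,5-dimethylhepta-1,3-dien-1-yl]-6-hydroxy-1,6,7,7a-tetrahydrocyclopenta[c]pyran-6-yl]ethan-1-one
Conditions: (Ph3P)AuNTf2 (2 mol %), CH2Cl2, 0 → 23 °C
Reagents that add atoms: none
Why: Alkynol cycloisomerisation (hydroalkoxylation) under π-acid catalysis by cationic monovalent gold; anti attack of the C1 hydroxyl at C3 should be 6-endo-dig because positive charge in the gold–alkyne complex is better stabilised at the dienyl-bearing C3 and the wide exocyclic angles of the cyclopentene disfavour the strained 5-exo bicycle, and protodeauration leaves the C3=C4 enol ether of ring A.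

**Step 12**
Reactants: 18 1-[(6S,7R,7aR)-7-(tert-butyldimethylsilyloxy)-3-[(1E,3Z,5S)-3,5-dimethylhepta-1,3-dien-1-yl]-6-hydroxy-1,6,7,7a-tetrahydrocyclopenta[c]pyran-6-yl]ethan-1-one
Product: 20 (7R,8R,8aR)-8-(tert-butyldimethylsilyloxy)-3-[(1E,3Z,5S)-3,5-dimethylhepta-1,3-dien-1-yl]-7-hydroxy-7-methyl-1,7,8,8a-tetrahydro-6H-isochromen-6-one, via aluminium alkoxide chelate 19 (not isolated)
Conditions: Al(OtBu)3 (2 equiv), toluene, 80 °C; then aq. potassium sodium tartrate
Reagents that add atoms: none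
Why: Ligand exchange gives the C6 aluminium alkoxide, whose metal also binds the acetyl oxygen; in this five-membered chelate the C6–C8 bond lies nearly parallel to the carbonyl π* orbital, and C8 shifts with retention from C6 to the acetyl carbon (new C7–C8 bond) while C6–O becomes the ketone. The closest known reaction is the α-ketol (acyloin) rearrangement of 1-acylcycloalkanols, as in the aluminium-alkoxide D-homoannulation of 17-hydroxy-20-keto steroids. Ring B arises by a 1,2-shift that enlarges the five-membered carbocycle by one carbon, so no exo or endo ring closure is involved. The one new stereocentre, C7, is set by the chelate: with the carbonyl oxygen syn to the C6 oxygen and the acetyl group on the face opposite the C8 silyloxy group, C8 attacks the exposed carbonyl face, which leaves the new hydroxyl cis to O8 and the methyl trans (7R), while C8 and C8a are untouched. The step needs C8 and not the vinylic C5 to migrate; only the C8 shift leaves C6 conjugated with C5=C4a–C4=C3–O2, so the developing ketone is stabilised as a vinylogous ester in the transition state and, the shift being reversible, in the product as well. Al(OtBu)3 is chosen because it should be too weak a Lewis acid to ionise the allylic C6–O bond and too weak a base to deprotonate C8a.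

**Step 13**
Reactants: 20 (7R,8R,8aR)-8-(tert-butyldimethylsilyloxy)-3-[(1E,3Z,5S)-3,5-dimethylhepta-1,3-dien-1-yl]-7-hydroxy-7-methyl-1,7,8,8a-tetrahydro-6H-isochromen-6-one
Product: 21 (7R,8R,8aR)-3-[(1E,3Z,5S)-3,5-dimethylhepta-1,3-dien-1-yl]-7,8-dihydroxy-7-methyl-1,7,8,8a-tetrahydro-6H-isochromen-6-one
Conditions: Bu4NF, AcOH (1:1), THF, 0 → 23 °C
Reagents that add atoms: none
Why: Fluoride desilylation driven by the Si–F bond; acetic acid buffers the medium so that the β-hydroxy ketone formed should not undergo retro-aldol cleavage or epimerise at C8a.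

**Step 14**
Reactants: 21 (7R,8R,8aR)-3-[(1E,3Z,5S)-3,5-dimethylhepta-1,3-dien-1-yl]-7,8-dihydroxy-7-methyl-1,7,8,8a-tetrahydro-6H-isochromen-6-one
Product: 22 (7R,8R,8aR)-3-[(1E,3Z,5S)-3,5-dimethylhepta-1,3-dien-1-yl]-7-hydroxy-7-methyl-6-oxo-6,7,8,8a-tetrahydro-1H-isochromen-8-yl acetate
Conditions: Ac2O, pyridine, DMAP (cat.), CH2Cl2, 0 °C
Reagents that add atoms: acetic anhydride, CC(=O)OC(C)=O
Why: DMAP-catalysed acylation should distinguish the secondary C8 hydroxyl from the tertiary C7 hydroxyl, which stays free.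

**Compound list**

1 | (S)-2-methylbutan-1-ol | CC[C@H](C)CO | starting material
2 | (S)-2-methylbutanal | CC[C@H](C)C=O | intermediate
3 | (2Z,4S)-2-iodo-4-methylhex-2-ene | CC[C@H](C)/C=C(C)\I | intermediate
4 | (E)-2-(3,3-diethoxyprop-1-en-1-yl)-4,4,5,5-tetramethyl-1,3,2-dioxaborolane | CCOC(OCC)/C=C/B1OC(C)(C)C(C)(C)O1 | starting material
5 | (2E,4Z,6S)-1,1-diethoxy-4,6-dimethylocta-2,4-diene | CC[C@H](C)/C=C(C)\C=C\C(OCC)OCC | intermediate (not isolated)
6 | (2E,4Z,6S)-4,6-dimethylocta-2,4-dienal | CC[C@H](C)/C=C(C)\C=C\C=O | intermediate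
7 | (3E,5Z,7S)-5,7-dimethylnona-3,5-dien-1-yne | CC[C@H](C)/C=C(C)\C=C\C#C | intermediate
8 | (R)-4-(tert-butyldimethylsilyloxy)cyclopent-2-en-1-one | O=C1C=C[C@H](O[Si](C)(C)C(C)(C)C)C1 | starting material
9 | lithium (S)-3-(tert-butyldimethylsilyloxy)cyclopenta-1,4-dien-1-olate (α′ enolate of 8) | [Li]OC1=C[C@@H](O[Si](C)(C)C(C)(C)C)C=C1 | intermediate (not isolated)
10 | (4S,5R)-4-(tert-butyldimethylsilyloxy)-5-(hydroxymethyl)cyclopent-2-en-1-one | O=C1C=C[C@H](O[Si](C)(C)C(C)(C)C)[C@H]1CO | intermediate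
11 | (4S,5R)-4-(tert-butyldimethylsilyloxy)-5-[(triethylsilyloxy)methyl]cyclopent-2-en-1-one | O=C1C=C[C@H](O[Si](C)(C)C(C)(C)C)[C@H]1CO[Si](CC)(CC)CC | intermediate
12 | lithium acetylide of 7, [(3E,5Z,7S)-5,7-dimethylnona-3,5-dien-1-yn-1-yl]lithium | CC[C@H](C)/C=C(C)\C=C\C#C[Li] | intermediate (not isolated)
13 | (1RS,4S,5R)-4-(tert-butyldimethylsilyloxy)-1-[(3E,5Z,7S)-5,7-dimethylnona-3,5-dien-1-yn-1-yl]-5-[(triethylsilyloxy)methyl]cyclopent-2-en-1-ol (both carbinol epimers) | CC[C@H](C)/C=C(C)\C=C\C#CC1(O)C=C[C@H](O[Si](C)(C)C(C)(C)C)[C@H]1CO[Si](CC)(CC)CC | intermediate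
14 | (4R,5R)-5-(tert-butyldimethylsilyloxy)-3-[(3E,5Z,7S)-5,7-dimethylnona-3,5-dien-1-yn-1-yl]-4-[(triethylsilyloxy)methyl]cyclopent-2-en-1-one | CC[C@H](C)/C=C(C)\C=C\C#CC1=CC(=O)[C@H](O[Si](C)(C)C(C)(C)C)[C@H]1CO[Si](CC)(CC)CC | intermediate
15 | (1S,4R,5R)-5-(tert-butyldimethylsilyloxy)-3-[(3E,5Z,7S)-5,7-dimethylnona-3,5-dien-1-yn-1-yl]-1-(1-ethoxyvinyl)-4-[(triethylsilyloxy)methyl]cyclopent-2-en-1-ol | CC[C@H](C)/C=C(C)\C=C\C#CC1=C[C@@](O)(C(=C)OCC)[C@H](O[Si](C)(C)C(C)(C)C)[C@H]1CO[Si](CC)(CC)CC | intermediate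
16 | 1-[(1S,4R,5R)-5-(tert-butyldimethylsilyloxy)-3-[(3E,5Z,7S)-5,7-dimethylnona-3,5-dien-1-yn-1-yl]-1-hydroxy-4-[(triethylsilyloxy)methyl]cyclopent-2-en-1-yl]ethan-1-one | CC[C@H](C)/C=C(C)\C=C\C#CC1=C[C@@](O)(C(C)=O)[C@H](O[Si](C)(C)C(C)(C)C)[C@H]1CO[Si](CC)(CC)CC | intermediate (not isolated)
17 | 1-[(1S,4R,5R)-5-(tert-butyldimethylsilyloxy)-3-[(3E,5Z,7S)-5,7-dimethylnona-3,5-dien-1-yn-1-yl]-1-hydroxy-4-(hydroxymethyl)cyclopent-2-en-1-yl]ethan-1-one | CC[C@H](C)/C=C(C)\C=C\C#CC1=C[C@@](O)(C(C)=O)[C@H](O[Si](C)(C)C(C)(C)C)[C@H]1CO | intermediate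
18 | 1-[(6S,7R,7aR)-7-(tert-butyldimethylsilyloxy)-3-[(1E,3Z,5S)-3,5-dimethylhepta-1,3-dien-1-yl]-6-hydroxy-1,6,7,7a-tetrahydrocyclopenta[c]pyran-6-yl]ethan-1-one | CC[C@H](C)/C=C(C)\C=C\C1=CC2=C[C@@](O)(C(C)=O)[C@H](O[Si](C)(C)C(C)(C)C)[C@H]2CO1 | intermediate (precursor of the key step)
19 | di-tert-butoxyaluminium alkoxide of 18, chelated by the acetyl oxygen | CC[C@H](C)/C=C(C)\C=C\C1=CC2=C[C@@](O[Al](OC(C)(C)C)OC(C)(C)C)(C(C)=O)[C@H](O[Si](C)(C)C(C)(C)C)[C@H]2CO1 | intermediate (not isolated)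
20 | (7R,8R,8aR)-8-(tert-butyldimethylsilyloxy)-3-[(1E,3Z,5S)-3,5-dimethylhepta-1,3-dien-1-yl]-7-hydroxy-7-methyl-1,7,8,8a-tetrahydro-6H-isochromen-6-one | CC[C@H](C)/C=C(C)\C=C\C1=CC2=CC(=O)[C@](C)(O)[C@H](O[Si](C)(C)C(C)(C)C)[C@H]2CO1 | intermediate (product of the key step)
21 | (7R,8R,8aR)-3-[(1E,3Z,5S)-3,5-dimethylhepta-1,3-dien-1-yl]-7,8-dihydroxy-7-methyl-1,7,8,8a-tetrahydro-6H-isochromen-6-one | CC[C@H](C)/C=C(C)\C=C\C1=CC2=CC(=O)[C@](C)(O)[C@H](O)[C@H]2CO1 | intermediate
22 | (7R,8R,8aR)-3-[(1E,3Z,5S)-3,5-dimethylhepta-1,3-dien-1-yl]-7-hydroxy-7-methyl-6-oxo-6,7,8,8a-tetrahydro-1H-isochromen-8-yl acetate | CC[C@H](C)/C=C(C)\C=C\C1=CC2=CC(=O)[C@](C)(O)[C@H](OC(C)=O)[C@H]2CO1 | target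

**Count**

Total step count: 14. Longest linear sequence: 12 steps (steps 1–4, then 7–14). The core branch from 8 is 10 steps (steps 5–14).

**Steps most likely to fail**

Step 12. The C6 alkoxide may ionise toward a vinylogous oxocarbenium ion and destroy the ring A enol ether, the vinylic C5 may compete as migrating group, or the shift may run through the non-chelated rotamer and give the C7 epimer. The fallback sets out from 17 and comes back at 20. The same 1,2-shift would be run one stage earlier, on the monocyclic ketol, which has no enol ether. Al(OtBu)3 in toluene at 80 °C should give the ring-enlarged hydroxy ynenone F1, because conjugation of the new ketone with C4a=C5 and the alkyne again favours migration of C8. Catalytic DBU in CH2Cl2 should then close ring A by 6-endo conjugate addition of the C1 hydroxyl to C3, now the δ-carbon of an ynenone.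

Step 11. Attack at C4 (5-exo) may compete, reversible hemiketal formation between the C1 hydroxyl and the acetyl group may slow the cyclisation, or the gold catalyst may degrade the polyene. The fallback sets out from 14 and comes back at 18. Ring A would be closed while C3 is still the δ-carbon of an ynenone. PPTS in MeOH at 0 °C should remove the primary silyl ether to give the hydroxy ynenone F2. Catalytic DBU should then give, by 6-endo oxa-Michael addition, the bicyclic dienone F3. 1-Ethoxyvinyllithium should add to C6 anti to the C8 silyloxy group to give the 1-ethoxyvinyl carbinol F4. Its enol ether would be hydrolysed in an acetate buffer near pH 5; general-acid catalysis is used there so that the easily ionised carbinol is spared.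

Step 8. The chromate may transpose slowly toward the carbon flanked by the silyloxy group, and the acidic hexavalent chromium reagent may strip the TES ether and over-oxidise the freed alcohol. The fallback sets out from 13 and comes back at 14. Transposition and oxidation would be separated. Ph3SiOReO3 (cat.) in Et2O at 0 °C should isomerise 13 by a 1,3-hydroxyl shift to the secondary allylic alcohol F5, the equilibrium being driven by conjugation of the new C4a=C5 bond with the alkyne. Dess–Martin periodinane with NaHCO3 in CH2Cl2 should then oxidise it to the ynenone.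

**Further compounds**

F1 | step 12 | (4R,5R,6R)-5-(tert-butyldimethylsilyloxy)-3-[(3E,5Z,7S)-5,7-dimethylnona-3,5-dien-1-yn-1-yl]-6-hydroxy-4-(hydroxymethyl)-6-methylcyclohex-2-en-1-one | CC[C@H](C)/C=C(C)\C=C\C#CC1=CC(=O)[C@](C)(O)[C@H](O[Si](C)(C)C(C)(C)C)[C@H]1CO
F2 | step 11 | (4R,5R)-5-(tert-butyldimethylsilyloxy)-3-[(3E,5Z,7S)-5,7-dimethylnona-3,5-dien-1-yn-1-yl]-4-(hydroxymethyl)cyclopent-2-en-1-one | CC[C@H](C)/C=C(C)\C=C\C#CC1=CC(=O)[C@H](O[Si](C)(C)C(C)(C)C)[C@H]1CO
F3 | step 11 | (7R,7aR)-7-(tert-butyldimethylsilyloxy)-3-[(1E,3Z,5S)-3,5-dimethylhepta-1,3-dien-1-yl]-7,7a-dihydrocyclopenta[c]pyran-6(1H)-one | CC[C@H](C)/C=C(C)\C=C\C1=CC2=CC(=O)[C@H](O[Si](C)(C)C(C)(C)C)[C@H]2CO1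
F4 | step 11 | (6S,7R,7aR)-7-(tert-butyldimethylsilyloxy)-3-[(1E,3Z,5S)-3,5-dimethylhepta-1,3-dien-1-yl]-6-(1-ethoxyvinyl)-1,6,7,7a-tetrahydrocyclopenta[c]pyran-6-ol | CC[C@H](C)/C=C(C)\C=C\C1=CC2=C[C@@](O)(C(=C)OCC)[C@H](O[Si](C)(C)C(C)(C)C)[C@H]2CO1
F5 | step 8 | (1RS,4R,5R)-5-(tert-butyldimethylsilyloxy)-3-[(3E,5Z,7S)-5,7-dimethylnona-3,5-dien-1-yn-1-yl]-4-[(triethylsilyloxy)methyl]cyclopent-2-en-1-ol | CC[C@H](C)/C=C(C)\C=C\C#CC1=CC(O)[C@H](O[Si](C)(C)C(C)(C)C)[C@H]1CO[Si](CC)(CC)CC
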